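**The decision.** Before I picked the initiator charge for the next run, I decided to reckon what the solid could supply.

| flask | solid monomer | initiator | time |
|---|---|---|---|
| epsilon | 0.20 M | 0.015 mM | 2.0 min |
| eta | 0.20 M | 0.040 mM | 2.0 min |
| zeta | 0.20 M | 0.12 mM | 2.0 min |
| alpha | 0.20 M | 0.40 mM | 2.0 min |
| gamma | 0.20 M | 1.2 mM | 2.0 min |

    free monomer + initiating radical → growing radical + monomer in chains (k1 = 9.2 × 10⁶ M⁻¹ s⁻¹)
    crystals ⇌ monomer in chains, rate k2*(cs2 - [monomer in chains]) while solid is left; crystals form when [monomer in chains] > cs2 (cs2 = 4.6 mM, k2 = 0.11 s⁻¹)
    free monomer + growing radical → monomer in chains + growing radical, rate k3*[growing radical]*[free monomer] (k3 = 1.0 × 10⁷ M⁻¹ s⁻¹)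
    free monomer + monomer in chains ⇌ idle adduct, settled at all times (K4 = 23 M⁻¹)
    solid monomer ⇌ free monomer, rate k5*(cs5 - [free monomer]) while solid is left; crystals form when [free monomer] > cs5 (cs5 = 0.11 M, k5 = 0.0020 s⁻¹)
    initiator → 2 initiating radical (k6 = 1.6 × 10⁻⁴ s⁻¹)
    2 growing radical → dead chain (k7 = 2.8 × 10⁸ M⁻¹ s⁻¹)

- percent here means solid monomer units held: one idle adduct counts as two
- what is said of monomer in chains includes crystals and idle adduct
- where a step has two of a species, its rate is k times that concentration squared, and two are used at each turn
- crystals, solid monomer is a solid; its amount is given per volume of the solution
- at the start none of the solid monomer is in solution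
- in an amount of monomer in chains, one idle adduct counts as one monomer in chains
- "hardly changes" means that all values lie within two and a half points (for a concentration: within two and a half percent of the largest)
- run time (epsilon): 2.0 min

- amount of monomer in chains at the end, in percent of the solid monomer charged for epsilon, eta, zeta, alpha, gamma, in this order
- the shape of the row from first to last (falls all the way / rises all the way / falls, then rises / hardly changes / rises, then falls)

**The ceiling.** Free monomer comes from the solid by the dissolving step, solid monomer ⇌ free monomer, rate k5*(cs5 - [free monomer]) while solid is left; crystals form when [free monomer] > cs5 (cs5 = 0.11 M, k5 = 0.0020 s⁻¹). Its rate is the coefficient 0.0020 s⁻¹ times the gap between the solubility 0.11 M and c(free monomer), so with c(free monomer) at zero it runs at coefficient times solubility, and any free monomer present slows it. Integrating that full rate over 2.0 min and dividing by the charge 0.20 M gave 13.2%. I called this the dissolving ceiling, the share of the solid monomer charged that can have entered solution by that time. Since it is less than the whole charge, solid monomer stays through the run. With nothing taking free monomer away, the same rate integrates to solubility times one minus the exponential of minus coefficient times time, which is 11.7% of the charge. The dissolved share therefore lies in a window 1.5 percentage points wide, and the initiator appears in neither end of it.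

**My rule.** My reckoning went no further: it gave a limit for the row and no point of it. So I resolved to take the smallest initiator charge whose row came within 2 percentage points of the ceiling.

**The forecast.** The forecast gave 9.2%, 10.6%, 11.6%, 12.3% and 12.7%, and called the shape rises all the way, on the ground that “at most about 13% of the charge can dissolve in 2 min”. It offered points where I had a limit, and its last point lies below my ceiling.

**The flask.** The row came out 8.73%, 10.2%, 11.4%, 12.2%, 12.6%, so its shape was rises all the way. In epsilon at the end, 87.4% of the charge was still solid monomer, so 12.6% had left the solid, against the ceiling of 13.2%. Against the same ceiling, eta stood 3 points short and zeta 1.8 points short, so the next run took zeta's 0.12 mM.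

(Its constants were drawn at random within sensible limits.)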